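**Retrosynthetic overview**
1. Kuwanon E (9) ⇒ its tetraacetate 8, opened in the last step by neutral global deacetylation.
2. The C5'–C1'' aryl–geranyl bond ⇒ aryl iodide 6 + geranyl acetate 7, joined by Ni-catalysed electroreductive cross-electrophile coupling (key step).
3. Iodide 6 ⇒ phenol 4, whose only free hydroxyl (4'-OH) directs iodination to C5'.
4. The 2'-oxygen ⇒ 1,2-acyloxy shift of B-ring p-quinol acetate 3, made by oxidative dearomatisation. The dienone C=O masks 4'-OH while the A ring is acetylated.
5. No ring is built. Rings A, C and B and the C2 (S) centre are bought intact in (2S)-naringenin (1), and C2 is never a reacting centre.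

Assumption: (2S)-(–)-naringenin is bought as the natural enantiomer. The lot's ee is confirmed by chiral HPLC, because racemic grades are also sold. B-ring locants follow the target numbering.

**Step 1**
Reactants: 1, (2S)-naringenin
Product: 2, (2S)-5,7-dihydroxy-2-(1-hydroxy-4-oxocyclohexa-2,5-dien-1-yl)chroman-4-one (B-ring p-quinol)
Conditions: PhI(OCOCF3)2 (1.5 equiv), MeCN–H2O 9:1 (0.01 M), 0 °C → rt
Reagents that add atoms: water, O
Why: Hypervalent-iodine oxidative dearomatisation of a 4-alkylphenol to a p-quinol (water attacks C1' of the aryloxy-iodane) is B-ring selective because the A-ring hydroxyls sit in a chelated vinylogous acid, as in the known one-step oxidation of unprotected apigenin to protoapigenone, and C2 is untouched while C1' is not stereogenic.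

**Step 2**
Reactants: 2
Product: 3, (2S)-2-(1-acetoxy-4-oxocyclohexa-2,5-dien-1-yl)-4-oxochroman-5,7-diyl diacetate
Conditions: Ac2O (6 equiv), pyridine, DMAP (cat.), CH2Cl2, 0 °C → rt
Reagents that add atoms: acetic anhydride, CC(=O)OC(C)=O
Why: Exhaustive DMAP-catalysed acetylation places the migrating group on the tertiary 1'-OH and deactivates the A ring in one operation, while the future 4'-OH stays masked as the dienone carbonyl and pyridine-level basicity does not open the flavanone.

**Step 3**
Reactants: 3
Product: 4, (2S)-2-(2-acetoxy-4-hydroxyphenyl)-4-oxochroman-5,7-diyl diacetate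
Conditions: BF3·OEt2 (2 equiv), CH2Cl2, –40 → 0 °C; cold aq NaHCO3 quench
Reagents that add atoms: none
Why: In this dienone–phenol rearrangement with 1,2-acyloxy migration (quinol acetate → resorcinol monoacetate), the acetate C=O adds to the adjacent activated β-carbon through a five-membered acetoxonium, C1'–O breaks and proton loss aromatises, so the C2'–O bond forms, only 4'-OH is released, both diastereotopic β-carbons give the same product, and C2 keeps all four bonds.

**Step 4**
Reactants: 4
Product: 6, (2S)-2-(2,4-diacetoxy-5-iodophenyl)-4-oxochroman-5,7-diyl diacetate, via iodophenol 5, (2S)-2-(2-acetoxy-4-hydroxy-5-iodophenyl)-4-oxochroman-5,7-diyl diacetate (not isolated)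
Conditions: NIS (1.05 equiv), TFA (0.3 equiv), MeCN, 0 °C; then pyridine, Ac2O, rt (one pot)
Reagents that add atoms: N-iodosuccinimide, O=C1CCC(=O)N1I; acetic anhydride, CC(=O)OC(C)=O
Why: Electrophilic aromatic iodination goes to the only strongly activated ring, ortho to the free 4'-OH and para to 2'-OAc (C5', since C3' is flanked by two oxygens and the acetylated acyl-bearing A ring is deactivated), and in-flask acetylation removes the acidic phenol before the reductive coupling.

**Step 5 (key step)**
Reactants: 6; 7, geranyl acetate [(2E)-3,7-dimethylocta-2,6-dien-1-yl acetate], 2 equiv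
Product: 8, (2S)-2-{2,4-diacetoxy-5-[(2E)-3,7-dimethylocta-2,6-dien-1-yl]phenyl}-4-oxochroman-5,7-diyl diacetate
Conditions: NiBr2·glyme (10 mol %), dtbbpy (12 mol %), nBu4NBF4 (0.1 M), DMA, undivided cell, Zn(+)/Ni foam(–), 5 mA, 2.3 F mol⁻¹, rt, N2
Reagents that add atoms: geranyl acetate (7), CC(C)=CCC/C(C)=C/COC(C)=O (delivers C10H17)
Why: Proposed new method: cathodically generated Ni(0)(dtbbpy) (about –1.2 V vs SCE, well positive of aryl-ketone and aryl-acetate reduction) inserts into C5'–I, one-electron reduction gives Ar–Ni(I), which ionises geranyl acetate to an Ar–Ni(III)(η3-geranyl) species that reductively eliminates at the unhindered CH2 terminus (linear product), the 2E geometry holding because syn/anti exchange would need σ-Ni at the tertiary carbon, while Zn2+ from the anode ties up the released acetate so the medium stays base-free and C2, the ketone and the four acetates survive; the closest known reaction type is Ni- or Co-catalysed reductive (electrochemical or Zn/Mn-driven) cross-electrophile coupling of aryl halides with simple allylic acetates, not yet shown for an isomerisable trisubstituted terpenyl acetate or for an epimerisable polyacetoxy flavanone.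

**Step 6**
Reactants: 8
Product: 9, Kuwanon E, (2S)-2-{5-[(2E)-3,7-dimethylocta-2,6-dien-1-yl]-2,4-dihydroxyphenyl}-5,7-dihydroxychroman-4-one
Conditions: NH4OAc (20 equiv), MeOH–H2O 4:1, rt → 35 °C; pH 6 work-up
Reagents that add atoms: none
Why: Neutral ammonium acetate-mediated cleavage of aryl acetates (about pH 7) frees all four phenols without the base- or acid-induced retro-oxa-Michael or quinone-methide ring opening that racemises flavanones, and without cyclising the ortho-geranylphenol to a chroman.

**Compound list**

| No. | Name | SMILES | Role |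
|---|---|---|---|
| 1 | (2S)-naringenin | `Oc1ccc([C@@H]2CC(=O)c3c(O)cc(O)cc3O2)cc1` | starting material |
| 2 | B-ring p-quinol of naringenin | `O=C1C=CC(O)([C@@H]2CC(=O)c3c(O)cc(O)cc3O2)C=C1` | intermediate |
| 3 | p-quinol triacetate | `CC(=O)OC1([C@@H]2CC(=O)c3c(OC(C)=O)cc(OC(C)=O)cc3O2)C=CC(=O)C=C1` | intermediate |
| 4 | 5,7,2'-triacetoxy-4'-hydroxyflavanone | `CC(=O)Oc1cc(O)ccc1[C@@H]2CC(=O)c3c(OC(C)=O)cc(OC(C)=O)cc3O2` | intermediate |
| 5 | 5'-iodo-5,7,2'-triacetoxy-4'-hydroxyflavanone | `CC(=O)Oc1cc(O)c(I)cc1[C@@H]2CC(=O)c3c(OC(C)=O)cc(OC(C)=O)cc3O2` | intermediate (not isolated) |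
| 6 | 5'-iodo-5,7,2',4'-tetraacetoxyflavanone | `CC(=O)Oc1cc(OC(C)=O)c(I)cc1[C@@H]2CC(=O)c3c(OC(C)=O)cc(OC(C)=O)cc3O2` | intermediate |
| 7 | geranyl acetate | `CC(C)=CCC/C(C)=C/COC(C)=O` | starting material |
| 8 | Kuwanon E tetraacetate | `CC(C)=CCC/C(C)=C/Cc1cc([C@@H]2CC(=O)c3c(OC(C)=O)cc(OC(C)=O)cc3O2)c(OC(C)=O)cc1OC(C)=O` | intermediate |
| 9 | Kuwanon E | `CC(C)=CCC/C(C)=C/Cc1cc([C@@H]2CC(=O)c3c(O)cc(O)cc3O2)c(O)cc1O` | target |

**Total step count:** 6 (step 4 is a one-pot, two-stage operation).
**Longest linear sequence:** 6 (1 → 9; geranyl acetate 7 is bought).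

**Steps most likely to fail**
1. **Step 5 (proposed new step).** The risks are hydrodeiodination, homocoupling, and leakage to branched or Z product.
   - Fallback (known chemistry): Pd(0)-catalysed Stille coupling of 6 with (E)-geranyltributylstannane under neutral conditions [Pd2(dba)3/AsPh3, DMF], the established way to make prenyl and geranyl arenes. It gives the same 8.
2. **Step 3.** The risks are C1'–C2 fragmentation to a hydroquinone monoacetate, carbon rather than acyloxy migration, and acid ionisation of C2–O1.
   - Fallback: stop the acetylation at the 5,7-diacetate by omitting DMAP, which leaves the tertiary 1'-OH free.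
   - Deliver the 2'-oxygen from that hydroxyl through a boronic acid tether (PhB(OH)2-mediated intramolecular oxa-Michael, known for γ-hydroxy enones).
   - Aromatise by acid dehydration to the 5,7-diacetoxy-2',4'-diol, then iodinate at C5' and peracetylate to the same 6.
3. **Step 1.** The risks are low yield from A-ring over-oxidation or dehydrogenation to the flavone.
   - Fallback: dye-sensitised photooxygenation of 1 (O2, rose bengal, visible light) to the 1'-hydroperoxy dienone through singlet oxygen, then Me2S reduction to 2. This avoids a two-electron phenoxenium pathway.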